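## Analysis of the target

The target is a 1-aryl-1,2-dihydronaphthalene. Ring B is a cyclohexadiene fused to the aromatic ring A at C4a/C8a. It carries the 4-hydroxy-3,5-dimethoxyphenyl ring C on C1, methyl groups on C2 and C3, and a C3=C4 alkene conjugated with ring A.

There are two adjacent stereocentres, C1 (S) and C2 (S). The aryl and methyl groups are cis on ring B, which corresponds to an anti relationship when the chain C3–C2–C1–C8a is drawn extended. This is the less stable arrangement.

C1 is doubly benzylic and C2 is allylic. Strong acid, strong base or oxidants could therefore epimerise C1, move the alkene, or aromatise ring B to the naphthalene. The two free phenols add sensitivity to oxidation.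

Rings A and C carry the same methoxy–hydroxy–methoxy triad, so the free hydroxyl groups cannot be revealed by a late selective demethylation. The difficulty is to make a pentasubstituted ring A with a free C7 hydroxyl between two methyl ethers while holding a cis C1/C2 pair next to a styrene-type alkene.

The strategy rests on the pattern C6 (OMe), C7 (OH), C8 (OMe) with the hydroxyl para to C4a. This pattern maps onto a 4-methoxyfuran bonded at C4a, whose ring oxygen becomes the C7 hydroxyl, and a methoxyalkyne that supplies C8a and C8.

## Retrosynthetic reasoning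

**22 from 21.** The last step only removes the silyl ether of ring C. The two phenols are told apart because the ring A hydroxyl is created free in the key step while the ring C hydroxyl is carried protected from the start. A triisopropylsilyl ether is used in place of a smaller silyl group because it has to survive hydroxide, carbonate and alkoxide in the middle of the route.

**21 from 19.** The bonds C4a–C8a and C7–C8 are cut, which opens rings A and B together. Cutting here means ring A is assembled from a furan and an alkyne with its oxygen pattern already in place, so no aromatic substitution or demethylation is needed. The forward reaction has to form two C–C bonds and open the oxygen bridge toward C7; it creates no lasting stereocentre. Precursor 19 must therefore already hold C1, C2 and the (Z)-C3=C4 alkene.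

**19 from 17.** The C8a≡C8–OMe unit is traced back to the CH2–CO2Me group of ester 17. The ester has the right carbon count and already contains the O–CH3 bond. It is converted to the alkyne by enol phosphate formation and elimination. This keeps the acid-labile ynol ether out of every step except the one before the cycloaddition.

**17 from 15 (through 16).** The C3–CH3 bond and the C4–H bond are cut, leading back to the alkyne of 15. An acyclic olefination would place the furyl group trans to the branched C2 substituent. Syn addition of hydrogen and methyl across the alkyne gives the Z isomer by mechanism.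

**15 from 14, and 14 from 10 and 11.** The bond between C4 and the furan carbon C4a is cut. The furan ring comes from methyl tetronate 11: an acetylide adds to the lactone carbonyl and the adduct dehydrates. This puts the side chain on the former carbonyl carbon and leaves the methoxy group at position 4, a substitution pattern that metalation of 3-methoxyfuran would not give. The side chain carries a carboxylic acid (10) at this stage because a carboxylate tolerates the organolithium; the methyl ester 15 is made afterwards.

**10 from 9, 7 and 6.** These are functional group changes. The CH2–CO2H group comes from the vinyl group of 7 by hydroboration and oxidation. The alkyne is hidden as a 1,1-dibromoalkene made from aldehyde 6, so that it is inert while the vinyl group is oxidised.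

**6 from 4 and 5; 4 from 2 and 3; 2 from 1.** The C1–C2 bond is cut. Both stereocentres are set in one step by joining the racemic allylic alcohol 4 with propanal 5 under two independent chiral catalysts. Alcohol 4 comes from vinylmagnesium bromide 3 and the silylated aldehyde 2, which comes from syringaldehyde 1.

## Alternatives that were turned down

**Alternative 1:** Ring B would be cut at C8a–C1, C2–C3 and C4–C4a. In the forward direction the aryne released from silylaryl triflate A1, the (Z)-propenylarene A2 and propyne A3 would be joined on zerovalent nickel carrying a chiral phosphine, giving the bis(methoxymethyl) ether A4.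
- For it: it is the most convergent plan, with ring B, the alkene and both stereocentres formed in one step from three simple pieces. Syn carbometalation would turn the Z geometry of A2 into the cis C1/C2 pair. On step count it is clearly better than the chosen route.
- Against it: four selectivities must be won in one unprecedented step. These are the orientation of the unsymmetrical aryne, the orientation of A3, incorporation of one alkene in competition with a second alkyne or aryne, and face selectivity on an unactivated 1,2-disubstituted alkene. The nickelacycle also has β-hydrogens at C1 and C2, so elimination to isomerised or aromatised products is likely.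
- Comparison: the chosen key step is also untested, but it forms no stereocentre and has one possible regiochemistry. All stereochemistry is set earlier by a documented catalytic reaction.

**Alternative 2:** The bonds C3–C4 and C4–C4a would be cut. In the forward direction the Lewis-acid-activated indanone A5 would take up one carbon from (trimethylsilyl)diazomethane A6 with migration of the ring A carbon, giving the cis 2-tetralone A7. The C3 methyl group and the C3=C4 alkene would follow by enol triflate formation and methylation.
- For it: every step is a known reaction type, the intermediates are robust, and the electron-rich aryl group should migrate in preference to C2. On precedent step by step it is stronger than the chosen route.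
- Against it: C2 sits next to a carbonyl in both A5 and A7, and the required cis arrangement is the less stable one. The Lewis acid of the ring expansion and the base of the enolisation can both epimerise it to trans. A5 also needs a pentasubstituted ring A with its C7 oxygen already differentiated.
- Comparison: in the chosen route C2 is next to a carbonyl only in aldehyde 6, which is consumed at once under neutral conditions, and ring A is built with its oxygen pattern rather than taken from a pre-differentiated arene.

**Alternative 3:** The C3=C4 alkene would be cut. In the forward direction the diene A8, with a vinyl group on ring A and an isopropenyl group on C2, would close with a second-generation Grubbs catalyst to the bis(silyl) ether A9.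
- For it: this ring closure is the most dependable of the four key steps. A trisubstituted styrene-type alkene in a six-membered ring forms readily under neutral conditions that leave C1 and C2 untouched. On the reliability of the key step it is stronger than the chosen route.
- Against it: the difficulty moves into A8. The diaryl methine C1 must be made between two electronically similar aryl rings, one of them flanked on both sides by substituents. The cis C1/C2 pair has to be set beside it, and ring A has to be functionalised stepwise with two phenol protections.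
- Comparison: the chosen strategy creates ring A with its substitution and its free phenol in one operation from a four-carbon lactone, and sets the stereodiad in one catalytic step on an unhindered monoaryl carbon.

Key step: step 12

Notation: Ar = 3,5-dimethoxy-4-[tri(propan-2-yl)silyloxy]phenyl; atom labels C1–C8a are those of the dihydronaphthalene of the target.

Assumption: in step 3 the (R)-ligand is taken to set the S configuration at the allylic carbon and the (R)-amine the S configuration at the α-carbon; each catalyst controls one centre independently, so either is exchanged for its mirror image if its sense of induction proves opposite.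

## Route

Step 1
Reactants: 1 syringaldehyde
Product: 2 3,5-dimethoxy-4-[tri(propan-2-yl)silyloxy]benzaldehyde
Conditions: i-Pr3SiCl, imidazole, DMF, 40 °C
Reagents that add atoms: chlorotri(propan-2-yl)silane, CC(C)[Si](Cl)(C(C)C)C(C)C
Why: O-silylation of the acidic phenol by substitution at silicon. The triisopropylsilyl aryl ether should survive the hydroxide, carbonate and alkoxide conditions of steps 5, 8, 9 and 10, where a tert-butyldimethylsilyl aryl ether would be at risk.

Step 2
Reactants: 2; 3 vinylmagnesium bromide
Product: 4 rac-1-Ar-prop-2-en-1-ol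
Conditions: THF, −78 to 0 °C; aq. NH4Cl
Reagents that add atoms: vinylmagnesium bromide 3, C=C[Mg]Br
Why: Grignard 1,2-addition to the aldehyde. The carbinol stereocentre is formed racemic on purpose, because step 3 is enantioconvergent through a common π-allyl intermediate.

Step 3
Reactants: 4; 5 propanal
Product: 6 (2S,3S)-3-Ar-2-methylpent-4-enal
Conditions: [Ir(cod)Cl]2 (3 mol%), (R)-N-(dinaphtho[2,1-d:1′,2′-f][1,3,2]dioxaphosphepin-4-yl)-5H-dibenzo[b,f]azepine (12 mol%), (R)-α,α-bis[3,5-bis(trifluoromethyl)phenyl]prolinol trimethylsilyl ether (10 mol%), (MeO)2P(O)OH, ClCH2CH2Cl, 25 °C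
Reagents that add atoms: propanal 5, CCC=O
Why: Dual-catalytic stereodivergent α-allylation of an aldehyde. The iridium–phosphoramidite–olefin catalyst ionises 4 to a π-allyl complex that is attacked at the aryl-bearing terminus and so sets C1, while the enamine of propanal with the chiral amine exposes one face and sets C2. The two catalysts act independently, so the anti (2S,3S) isomer is reached by the pairing of their configurations.

Step 4
Reactants: 6
Product: 7 (3S,4S)-4-Ar-1,1-dibromo-3-methylhexa-1,5-diene
Conditions: CBr4, PPh3, Zn, CH2Cl2, 0 °C to rt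
Reagents that add atoms: tetrabromomethane, BrC(Br)(Br)Br
Why: First stage of the Corey–Fuchs homologation, a Wittig-type dibromomethylenation. The neutral zinc variant should not epimerise the α-stereocentre C2, and the dibromoalkene masks the alkyne as a group inert to borane and oxidant in steps 5 and 6.

Step 5
Reactants: 7
Product: 9 (3S,4S)-3-Ar-6,6-dibromo-4-methylhex-5-en-1-ol, via B-alkyl-9-borabicyclononane 8 (not isolated)
Conditions: 9-borabicyclo[3.3.1]nonane, THF, 0 °C to rt; then aq. NaOH, 30% H2O2, 0 °C
Reagents that add atoms: hydrogen peroxide, OO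
Why: Anti-Markovnikov hydroboration–oxidation. The bulky borane should react only with the monosubstituted vinyl group and leave the hindered, electron-poor dibromoalkene alone; no stereocentre is touched.

Step 6
Reactants: 9
Product: 10 (3S,4S)-3-Ar-6,6-dibromo-4-methylhex-5-enoic acid
Conditions: (2,2,6,6-tetramethylpiperidin-1-yl)oxyl (cat.), PhI(OAc)2, MeCN/H2O, rt
Reagents that add atoms: water, O
Why: Oxoammonium-mediated oxidation of the primary alcohol through the aldehyde hydrate to the acid. The acid oxidation level is reached before the furan exists, and as its carboxylate the acid is inert to the organolithium of step 7.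

Step 7
Reactants: 10; 11 methyl tetronate
Product: 14 (3S,4S)-3-Ar-6-(4-methoxyfuran-2-yl)-4-methylhex-5-ynoic acid, via alkynyl carboxylate 12 (not isolated), via lactol 13 (not isolated)
Conditions: NaH, THF, 0 °C; n-BuLi (2.1 equiv), −78 °C; CeCl3, −78 °C; 11, −78 to −20 °C; then aq. HCl; TsOH (cat.), CH2Cl2, rt
Reagents that add atoms: methyl tetronate 11, COC1=CC(=O)OC1
Why: Second stage of the Corey–Fuchs sequence (bromine–lithium exchange, Fritsch–Buttenberg–Wiechell rearrangement, deprotonation) gives the acetylide of 12 while the acid is masked as its carboxylate. The organocerium reagent should add 1,2 to the lactone carbonyl rather than remove a C5 proton of 11. Acid then dehydrates lactol 13 to the aromatic furan, the classical butenolide-to-furan conversion, which fixes the side chain on furan C2 and the methoxy group on C4; the lactol carbon is a transient stereocentre.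

Step 8
Reactants: 14
Product: 15 methyl (3S,4S)-3-Ar-6-(4-methoxyfuran-2-yl)-4-methylhex-5-ynoate
Conditions: MeI, K2CO3, DMF, rt
Reagents that add atoms: iodomethane, CI
Why: SN2 O-methylation of the carboxylate under mild base, which the methoxyfuran and the silyl ether tolerate. The O–CH3 bond made here becomes the C8 methoxy group of the target.

Step 9
Reactants: 15
Product: 16 methyl (3S,4S,5Z)-3-Ar-6-(4-methoxyfuran-2-yl)-4-methyl-5-(4,4,5,5-tetramethyl-1,3,2-dioxaborolan-2-yl)hex-5-enoate
Conditions: CuCl (5 mol%), Xantphos (5 mol%), NaOt-Bu (10 mol%), B2pin2, MeOH, THF, rt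
Reagents that add atoms: bis(pinacolato)diboron, CC1(C)OB(OC1(C)C)B1OC(C)(C)C(C)(C)O1
Why: Copper-catalysed formal hydroboration of a heteroaryl alkyne: syn borylcupration places copper on the furyl-bearing carbon C4 and boron on C3, and methanol then protonates the C–Cu bond with retention. Hydrogen and boron end up on the same side, so the furan and C2 are cis.

Step 10
Reactants: 16
Product: 17 methyl (3S,4S,5Z)-3-Ar-6-(4-methoxyfuran-2-yl)-4,5-dimethylhex-5-enoate
Conditions: Pd(dppf)Cl2 (5 mol%), K3PO4, MeI, DMF/H2O, 60 °C
Reagents that add atoms: iodomethane, CI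
Why: Suzuki–Miyaura methylation of the alkenylboronate, which proceeds with retention of alkene geometry and so gives the (Z)-trisubstituted alkene. The ester and silyl ether tolerate the mild phosphate base.

Step 11
Reactants: 17
Product: 19 2-[(1Z,3S,4S)-4-Ar-6-methoxy-2,3-dimethylhex-1-en-5-yn-1-yl]-4-methoxyfuran, via ketene acetal phosphate 18 (not isolated)
Conditions: LiN(i-Pr)2, THF, −78 °C; (EtO)2P(O)Cl, DMPU, −78 °C; then t-BuLi, −100 to −78 °C
Reagents that add atoms: none
Why: Known conversion of an ester into a 1-alkoxyalkyne: the enolate is phosphorylated on oxygen, and t-BuLi then removes the vinylic proton with loss of diethyl phosphate (β-elimination). The methoxy oxygen of the ester is retained, and C1 and C2 are not part of the reacting system.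

Step 12
Reactants: 19
Product: 21 (7S,8S)-8-Ar-1,3-dimethoxy-6,7-dimethyl-7,8-dihydronaphthalen-2-ol, via oxanorbornadiene 20 (not isolated)
Conditions: degassed PhMe (0.01 M), 2,6-di-tert-butyl-4-methylpyridine (0.2 equiv), BHT (cat.), sealed tube, 170 °C
Reagents that add atoms: none
Why: Proposed new method: a thermal intramolecular furan–alkyne Diels–Alder reaction in which the dienophile is a methyl ynol ether, followed by aromatising opening of the 7-oxanorbornadiene; the closest known reaction type is the intramolecular Diels–Alder reaction of furans with tethered alkynes that ends in a phenol. The 4-methoxyfuran (C4a, C5, C6, C7) is the four-electron component and C8a≡C8 the two-electron component, and the (Z)-C3=C4 alkene with its four-atom tether holds the alkyne over the furan so that C4a–C8a and C7–C8 form on one face in one step. Ring B closes as a six-membered carbocycle through the C4a–C8a bond, the only regiochemistry the tether allows, and ring A closes through the C7–C8 bond as the six-membered ring of oxanorbornadiene 20. Heterolysis of the C4a–O bond then gives a cation at C4a that is delocalised onto C6 and C8, both bearing methoxy groups, and into the C3=C4 alkene, and loss of the C7 proton gives the benzene ring with the former furan oxygen as the C7 hydroxyl. No lasting stereocentre is formed: the two bridgehead centres of 20 disappear on aromatisation, and C1 and C2, set in step 3, are not involved. The selectivity needed is the direction of bridge opening, secured because only C4a–O cleavage gives a methoxy-stabilised cation and only C7 has a hydrogen to lose, and retention at C1, secured by neutral, base-buffered conditions. Diene and dienophile are both electron-rich, so the reaction depends on the tether and on high temperature; a methyl ynol ether cannot fragment to a ketene by a retro-ene path.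

Step 13
Reactants: 21
Product: 22 (7S,8S)-8-(4-hydroxy-3,5-dimethoxyphenyl)-1,3-dimethoxy-6,7-dimethyl-7,8-dihydronaphthalen-2-ol
Conditions: Bu4NF, AcOH, THF, 0 °C
Reagents that add atoms: none
Why: Fluoride cleavage of the aryl silyl ether. Acetic acid buffers the phenoxides so that the doubly benzylic C1 and the C3=C4 alkene are not exposed to strong base.

## Compound list

1 | syringaldehyde (4-hydroxy-3,5-dimethoxybenzaldehyde) | COc1cc(C=O)cc(OC)c1O | starting material
2 | 3,5-dimethoxy-4-[tri(propan-2-yl)silyloxy]benzaldehyde | COc1cc(C=O)cc(OC)c1O[Si](C(C)C)(C(C)C)C(C)C | intermediate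
3 | vinylmagnesium bromide | C=C[Mg]Br | starting material
4 | rac-1-{3,5-dimethoxy-4-[tri(propan-2-yl)silyloxy]phenyl}prop-2-en-1-ol | COc1cc(C(O)C=C)cc(OC)c1O[Si](C(C)C)(C(C)C)C(C)C | intermediate
5 | propanal | CCC=O | starting material
6 | (2S,3S)-3-Ar-2-methylpent-4-enal | O=C[C@@H](C)[C@H](C=C)c1cc(OC)c(O[Si](C(C)C)(C(C)C)C(C)C)c(OC)c1 | intermediate
7 | (3S,4S)-4-Ar-1,1-dibromo-3-methylhexa-1,5-diene | BrC(Br)=C[C@@H](C)[C@H](C=C)c1cc(OC)c(O[Si](C(C)C)(C(C)C)C(C)C)c(OC)c1 | intermediate
8 | 9-[(3S,4S)-3-Ar-6,6-dibromo-4-methylhex-5-en-1-yl]-9-borabicyclo[3.3.1]nonane (not isolated) | BrC(Br)=C[C@@H](C)[C@H](CCB1C2CCCC1CCC2)c1cc(OC)c(O[Si](C(C)C)(C(C)C)C(C)C)c(OC)c1 | intermediate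
9 | (3S,4S)-3-Ar-6,6-dibromo-4-methylhex-5-en-1-ol | BrC(Br)=C[C@@H](C)[C@H](CCO)c1cc(OC)c(O[Si](C(C)C)(C(C)C)C(C)C)c(OC)c1 | intermediate
10 | (3S,4S)-3-Ar-6,6-dibromo-4-methylhex-5-enoic acid | BrC(Br)=C[C@@H](C)[C@H](CC(=O)O)c1cc(OC)c(O[Si](C(C)C)(C(C)C)C(C)C)c(OC)c1 | intermediate
11 | methyl tetronate (4-methoxy-2(5H)-furanone) | COC1=CC(=O)OC1 | starting material
12 | (3S,4S)-3-Ar-4-methylhex-5-ynoic acid, present as its carboxylate acetylide (not isolated) | C#C[C@@H](C)[C@H](CC(=O)O)c1cc(OC)c(O[Si](C(C)C)(C(C)C)C(C)C)c(OC)c1 | intermediate
13 | (3S,4S)-3-Ar-6-(2-hydroxy-4-methoxy-2,5-dihydrofuran-2-yl)-4-methylhex-5-ynoic acid, both epimers at the lactol carbon (not isolated) | COC1=CC(O)(C#C[C@@H](C)[C@H](CC(=O)O)c2cc(OC)c(O[Si](C(C)C)(C(C)C)C(C)C)c(OC)c2)OC1 | intermediate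
14 | (3S,4S)-3-Ar-6-(4-methoxyfuran-2-yl)-4-methylhex-5-ynoic acid | COc1coc(C#C[C@@H](C)[C@H](CC(=O)O)c2cc(OC)c(O[Si](C(C)C)(C(C)C)C(C)C)c(OC)c2)c1 | intermediate
15 | methyl (3S,4S)-3-Ar-6-(4-methoxyfuran-2-yl)-4-methylhex-5-ynoate | COc1coc(C#C[C@@H](C)[C@H](CC(=O)OC)c2cc(OC)c(O[Si](C(C)C)(C(C)C)C(C)C)c(OC)c2)c1 | intermediate
16 | methyl (3S,4S,5Z)-3-Ar-6-(4-methoxyfuran-2-yl)-4-methyl-5-(4,4,5,5-tetramethyl-1,3,2-dioxaborolan-2-yl)hex-5-enoate | COc1coc(/C=C(/B2OC(C)(C)C(C)(C)O2)[C@@H](C)[C@H](CC(=O)OC)c3cc(OC)c(O[Si](C(C)C)(C(C)C)C(C)C)c(OC)c3)c1 | intermediate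
17 | methyl (3S,4S,5Z)-3-Ar-6-(4-methoxyfuran-2-yl)-4,5-dimethylhex-5-enoate | COc1coc(/C=C(/C)[C@@H](C)[C@H](CC(=O)OC)c2cc(OC)c(O[Si](C(C)C)(C(C)C)C(C)C)c(OC)c2)c1 | intermediate
18 | diethyl [(3R,4S,5Z)-3-Ar-1-methoxy-6-(4-methoxyfuran-2-yl)-4,5-dimethylhexa-1,5-dien-1-yl] phosphate, enol geometry undefined, same spatial arrangement at both stereocentres as 17 (not isolated) | COc1coc(/C=C(/C)[C@@H](C)[C@H](C=C(OC)OP(=O)(OCC)OCC)c2cc(OC)c(O[Si](C(C)C)(C(C)C)C(C)C)c(OC)c2)c1 | intermediate
19 | 2-[(1Z,3S,4S)-4-Ar-6-methoxy-2,3-dimethylhex-1-en-5-yn-1-yl]-4-methoxyfuran | COc1coc(/C=C(/C)[C@@H](C)[C@H](C#COC)c2cc(OC)c(O[Si](C(C)C)(C(C)C)C(C)C)c(OC)c2)c1 | intermediate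
20 | oxanorbornadiene: ring B fused to a 7-oxabicyclo[2.2.1]hepta-2,5-diene with the oxygen bridging C4a and C7, double bonds C5=C6 and C8=C8a, C1 and C2 as in 19, bridgehead configuration undefined (not isolated) | COC1=CC23OC1C(OC)=C2[C@H](c4cc(OC)c(O[Si](C(C)C)(C(C)C)C(C)C)c(OC)c4)[C@H](C)C(C)=C3 | intermediate
21 | (7S,8S)-8-Ar-1,3-dimethoxy-6,7-dimethyl-7,8-dihydronaphthalen-2-ol | COc1cc([C@H]2c3c(cc(OC)c(O)c3OC)C=C(C)[C@H]2C)cc(OC)c1O[Si](C(C)C)(C(C)C)C(C)C | intermediate
22 | (7S,8S)-8-(4-hydroxy-3,5-dimethoxyphenyl)-1,3-dimethoxy-6,7-dimethyl-7,8-dihydronaphthalen-2-ol (CNP0141907.1) | COc1cc([C@H]2c3c(cc(OC)c(O)c3OC)C=C(C)[C@H]2C)cc(OC)c1O | target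

## Step count and least certain steps

Total step count: 13. Longest linear sequence: 13 steps from syringaldehyde 1.

**Step 12 (key step, proposed new method).** The most likely failure is that no cycloaddition takes place at temperatures the substrate survives. Furan and ynol ether are both electron-rich, so decomposition of the ynol ether or of the methoxyfuran may outrun ring closure, and prolonged heating may erode the C1 configuration.

The fallback uses known reactions, sets out from 17 and returns at 21:
- Ester 17 is reduced with i-Bu2AlH at −78 °C to (3S,4S,5Z)-3-Ar-6-(4-methoxyfuran-2-yl)-4,5-dimethylhex-5-enal F1.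
- F1 is converted without change in carbon count into the terminal alkyne 2-[(1Z,3S,4R)-4-Ar-2,3-dimethylhex-1-en-5-yn-1-yl]-4-methoxyfuran F2 by alkenyl nonaflate formation and elimination (C4F9SO2F, phosphazene base, DMF). The descriptor at the aryl-bearing carbon changes by priority only.
- Heating F2 is an intramolecular furan Diels–Alder reaction with an unactivated alkyne of the documented kind. It should give (7S,8S)-8-Ar-3-methoxy-6,7-dimethyl-7,8-dihydronaphthalen-2-ol F3, which lacks only the C8 methoxy group.
- ortho-Bromination of the phenol (N-bromosuccinimide, i-Pr2NH, CH2Cl2, −78 °C) gives (7S,8S)-8-Ar-1-bromo-3-methoxy-6,7-dimethyl-7,8-dihydronaphthalen-2-ol F4. C8 is the only free position ortho or para to the hydroxyl.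
- Ullmann-type methoxylation (CuI, NaOMe, MeOH/DMF, heat) replaces bromine by methoxy and rejoins the route at 21.

**Step 7.** The acetylide may remove a C5 proton of 11, giving the aromatic furanolate, instead of adding to the carbonyl. Ring opening of the lactol to the ynone may also allow further addition.

The fallback sets out from 10 and 11 and returns at 14:
- 11 is opened with MeNHOMe·HCl and Me3Al to (E)-4-hydroxy-N,3-dimethoxy-N-methylbut-2-enamide F5.
- F5 is silylated (Et3SiCl, imidazole) to (E)-N,3-dimethoxy-N-methyl-4-(triethylsilyloxy)but-2-enamide F6. This acyclic amide cannot form an aromatic anion, and its chelated adduct stops at the ketone.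
- The acetylide made from 10 as in step 7 adds to F6 to give (3S,4S,8E)-3-Ar-9-methoxy-4-methyl-7-oxo-10-(triethylsilyloxy)dec-8-en-5-ynoic acid F7.
- Aqueous acid removes the silyl group, and the hydroxy ketone closes and dehydrates to 14.

**Step 11.** t-BuLi may attack phosphorus and return the ester. It may also deprotonate the benzylic C1–H next to the ketene acetal, with loss of configuration, while lithiation of furan C5 consumes base.

The fallback sets out from 17 and returns at 19. It uses the double elimination of an α-chloro acetal, the reaction by which methoxyacetylene itself is made: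
- The enolate of 17 (LiN(i-Pr)2) is chlorinated with C2Cl6 to the methyl 2-chloro derivative of 17, F8 (both epimers at the chlorinated carbon).
- i-Bu2AlH at −78 °C gives the 2-chloro aldehyde F9.
- HC(OMe)3 with pyridinium p-toluenesulfonate gives the 2-chloro dimethyl acetal F10.
- LiNEt2 (3 equiv, THF, −78 to 0 °C) removes methanol and then hydrogen chloride to give 19.

**Step 9.** Borylcupration may occur with the opposite regiochemistry, because the branched C2 substituent crowds the carbon that must take boron. The hindered boronate may then undergo protodeboronation in step 10.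

The fallback sets out from 15 and returns at 17. Ni(acac)2-catalysed syn methylzincation with Me2Zn (THF/NMP, −35 °C) places methyl on the carbon remote from the furan, and protonolysis gives 17 directly. No new compound arises (F0).

## Further compounds

F1 | step 12 | (3S,4S,5Z)-3-Ar-6-(4-methoxyfuran-2-yl)-4,5-dimethylhex-5-enal | COc1coc(/C=C(/C)[C@@H](C)[C@H](CC=O)c2cc(OC)c(O[Si](C(C)C)(C(C)C)C(C)C)c(OC)c2)c1
F2 | step 12 | 2-[(1Z,3S,4R)-4-Ar-2,3-dimethylhex-1-en-5-yn-1-yl]-4-methoxyfuran | COc1coc(/C=C(/C)[C@@H](C)[C@H](C#C)c2cc(OC)c(O[Si](C(C)C)(C(C)C)C(C)C)c(OC)c2)c1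
F3 | step 12 | (7S,8S)-8-Ar-3-methoxy-6,7-dimethyl-7,8-dihydronaphthalen-2-ol | COc1cc([C@H]2c3c(cc(OC)c(O)c3)C=C(C)[C@H]2C)cc(OC)c1O[Si](C(C)C)(C(C)C)C(C)C
F4 | step 12 | (7S,8S)-8-Ar-1-bromo-3-methoxy-6,7-dimethyl-7,8-dihydronaphthalen-2-ol | COc1cc([C@H]2c3c(cc(OC)c(O)c3Br)C=C(C)[C@H]2C)cc(OC)c1O[Si](C(C)C)(C(C)C)C(C)C
F5 | step 7 | (E)-4-hydroxy-N,3-dimethoxy-N-methylbut-2-enamide | CON(C)C(=O)/C=C(/OC)CO
F6 | step 7 | (E)-N,3-dimethoxy-N-methyl-4-(triethylsilyloxy)but-2-enamide | CON(C)C(=O)/C=C(/OC)CO[Si](CC)(CC)CC
F7 | step 7 | (3S,4S,8E)-3-Ar-9-methoxy-4-methyl-7-oxo-10-(triethylsilyloxy)dec-8-en-5-ynoic acid | O=C(/C=C(/OC)CO[Si](CC)(CC)CC)C#C[C@@H](C)[C@H](CC(=O)O)c1cc(OC)c(O[Si](C(C)C)(C(C)C)C(C)C)c(OC)c1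
F8 | step 11 | methyl 2-chloro derivative of 17, both epimers at the chlorinated carbon, other stereocentres and Z-alkene as in 17 | COc1coc(/C=C(/C)[C@@H](C)[C@H](C(Cl)C(=O)OC)c2cc(OC)c(O[Si](C(C)C)(C(C)C)C(C)C)c(OC)c2)c1
F9 | step 11 | 2-chloro aldehyde from F8, both epimers at the chlorinated carbon | COc1coc(/C=C(/C)[C@@H](C)[C@H](C(Cl)C=O)c2cc(OC)c(O[Si](C(C)C)(C(C)C)C(C)C)c(OC)c2)c1
F10 | step 11 | 2-chloro dimethyl acetal from F9, both epimers at the chlorinated carbon | COc1coc(/C=C(/C)[C@@H](C)[C@H](C(Cl)C(OC)OC)c2cc(OC)c(O[Si](C(C)C)(C(C)C)C(C)C)c(OC)c2)c1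
F0 | step 9 | none | none
A1 | alternative 1 | 3,5-dimethoxy-4-(methoxymethoxy)-2-(trimethylsilyl)phenyl trifluoromethanesulfonate | COCOc1c(OC)cc(OS(=O)(=O)C(F)(F)F)c([Si](C)(C)C)c1OC
A2 | alternative 1 | 1,3-dimethoxy-2-(methoxymethoxy)-5-[(1Z)-prop-1-en-1-yl]benzene | COCOc1c(OC)cc(/C=C\C)cc1OC
A3 | alternative 1 | propyne | CC#C
A4 | alternative 1 | bis(methoxymethyl) ether of the target | COc1cc([C@H]2c3c(cc(OC)c(OCOC)c3OC)C=C(C)[C@H]2C)cc(OC)c1OCOC
A5 | alternative 2 | cis-(2S,3S)-5-(tert-butyldimethylsilyloxy)-3-[4-(tert-butyldimethylsilyloxy)-3,5-dimethoxyphenyl]-4,6-dimethoxy-2-methylindan-1-one | COc1cc([C@H]2c3c(cc(OC)c(O[Si](C)(C)C(C)(C)C)c3OC)C(=O)[C@H]2C)cc(OC)c1O[Si](C)(C)C(C)(C)C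
A6 | alternative 2 | (trimethylsilyl)diazomethane | C[Si](C)(C)C=[N+]=[N-]
A7 | alternative 2 | cis-1-aryl-2-methyl-3-oxotetralin, bis(tert-butyldimethylsilyl) ether | COc1cc([C@H]2c3c(cc(OC)c(O[Si](C)(C)C(C)(C)C)c3OC)CC(=O)[C@H]2C)cc(OC)c1O[Si](C)(C)C(C)(C)C
A8 | alternative 3 | ring-closing metathesis diene with vinyl on ring A and isopropenyl on C2, bis(tert-butyldimethylsilyl) ether | COc1cc([C@@H](c2c(C=C)cc(OC)c(O[Si](C)(C)C(C)(C)C)c2OC)[C@H](C)C(C)=C)cc(OC)c1O[Si](C)(C)C(C)(C)C
A9 | alternative 3 | bis(tert-butyldimethylsilyl) ether of the target | COc1cc([C@H]2c3c(cc(OC)c(O[Si](C)(C)C(C)(C)C)c3OC)C=C(C)[C@H]2C)cc(OC)c1O[Si](C)(C)C(C)(C)C
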